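**Plan**

1. Ring locants (hydroxy‑acid half): C1 = CH–iPr, C2 and C3 = the two CH2, C4 = carbinol carbon, C5 = CO2H carbon, C6 = side‑chain carbon. The inter‑half ester C–O is cut; both halves come from one cis‑fused hydroxy γ‑lactone (C4–CH2–O–CO–C5) that already carries the side chain: dehydration gives the butenolide half, lactone opening the hydroxy‑acid half.
2. Further cuts: the side‑chain C=C (Wittig at a C6 aldehyde), the lactone C–O and C4–O (enolate hydroxylation, α‑hydroxy‑ester reduction), then ring bond C2–C3, then C5–C6 (SN2′) and C1–C6 (Michael).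
3. Enabling feature: C3 is an unsubstituted CH2 next to C4; C4 with its CH2O carbon and C5 with its carboxyl form a succinate, so with C3=C4 they are an itaconate (2‑alkylacrylate) whose CH2 terminus is C3. A primary radical at C2, released from a CH2CO2H group on C1, closes the cyclohexane on it in the 6‑endo mode.
4. Forward order: C1–C6, C5–C6, ring closure C2–C3, equilibration, C4–OH, lactone, side chain; then divergence, esterification, deprotection.
5. Stereochemistry: C1 from the iminium‑catalysed malonate addition; C5 and C6 by equilibration to the all‑equatorial triester anchored by C1; C4 by equatorial attack of the oxidant on the ester enolate (checked by cis‑lactonisation); both alkenes E from the stabilised ylide.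

Key step: step 5

Assumption: allyl (triphenylphosphoranylidene)acetate and (triisopropylsiloxy)methyl chloride are taken as purchasable catalogue reagents.

**Route**

Step 1
Reactants: 1 dimethyl itaconate
Product: 3 dimethyl 2-(bromomethyl)fumarate, via dibromide 2 (not isolated)
Conditions: Br2, CH2Cl2, 0 °C to rt; then Et3N, 0 °C
Reagents that add atoms: bromine, BrBr
Why: Bromine adds to the 1,1‑disubstituted alkene and base then removes HBr through the acidic CH2 next to the second ester, which should give the conjugated allylic bromide (bromination–dehydrobromination).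

Step 2
Reactants: 4 (E)-4-methylpent-2-enal; 5 dibenzyl malonate
Product: 6 dibenzyl 2-[(3R)-4-methyl-1-oxopentan-3-yl]malonate
Conditions: (R)-2-{bis[3,5-bis(trifluoromethyl)phenyl](trimethylsilyloxy)methyl}pyrrolidine (10 mol %), EtOH, 0 °C
Reagents that add atoms: none
Why: Iminium‑catalysed Michael addition; the (R)‑diarylprolinol silyl ether shields one face of the (E)‑iminium ion so the malonate should add to the other face of the β‑carbon and set the isopropyl‑bearing centre (future C1) as R.

Step 3
Reactants: 6 malonate aldehyde; 3 dimethyl 2-(bromomethyl)fumarate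
Product: 8 itaconate aldehyde (tetraester, both C5 epimers), via allylammonium bromide 7 (not isolated)
Conditions: 3, DABCO (1.1 equiv), MeCN, rt; then 6, Cs2CO3, 0 °C to rt
Reagents that add atoms: none
Why: Lewis‑base‑mediated SN2′ substitution of a Morita–Baylis–Hillman‑type electrophile: the malonate anion adds to the CH= carbon of the ammonium salt and DABCO is expelled, which forms C5–C6 and regenerates the acrylate C3=C4; C5 is formed without control and is corrected in step 6.

Step 4
Reactants: 8 itaconate aldehyde
Product: 9 itaconate acid (CH2CO2H on C1)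
Conditions: NaClO2, NaH2PO4, 2-methyl-2-butene, t-BuOH–H2O, 0 °C to rt
Reagents that add atoms: sodium chlorite, [Na+].[O-]Cl=O
Why: Pinnick oxidation should convert the aldehyde into the acid without touching the acrylate, with 2‑methyl‑2‑butene scavenging HOCl.

Step 5
Reactants: 9 itaconate acid
Product: 11 cyclohexane tetraester, via redox-active ester 10 (not isolated)
Conditions: N-hydroxyphthalimide, N,N'-diisopropylcarbodiimide, DMAP (cat.), CH2Cl2, rt; then Ru(bpy)3(PF6)2 (1 mol %), diethyl 2,6-dimethyl-1,4-dihydropyridine-3,5-dicarboxylate, i-Pr2NEt, CH2Cl2 (0.01 M), blue LEDs, rt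
Reagents that add atoms: none
Why: The N‑acyloxyphthalimide 10 accepts one electron from the reduced photocatalyst and fragments to phthalimide anion, CO2 and the primary radical at C2, which adds to the CH2 terminus (C3) of the 2‑substituted acrylate and so forms C2–C3; the tertiary α‑ester radical at C4 then takes a hydrogen atom from the dihydropyridine. The closest known reaction type is the decarboxylative Giese reaction of redox‑active esters, here intramolecular on a 2‑alkylacrylate. The cyclohexane closes in the 6‑endo‑trig mode. The only new stereocentre, C4, arises by unselective hydrogen transfer and C5 is already an epimer mixture; both are α to esters and are set later (steps 6 and 8), while C1 is untouched. The step needs 6‑endo rather than 5‑exo closure, and ring closure ahead of hydrogen transfer or intermolecular addition: attack at C4 would hit a fully substituted carbon and give an unstabilised primary radical, attack at C3 is unhindered and gives the ester‑stabilised radical, and the geminal diester at C6 (Thorpe–Ingold effect) and high dilution favour the intramolecular path.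

Step 6
Reactants: 11 cyclohexane tetraester
Product: 13 all-trans triester, via triester epimer mixture 12 (not isolated)
Conditions: LiCl, H2O, DMSO, 150 °C; then KOtBu (0.2 equiv), t-BuOH–THF, rt
Reagents that add atoms: none
Why: Krapcho dealkoxycarbonylation removes one benzyl ester of the geminal diester, and alkoxide‑mediated epimerisation of the three enolisable ester α‑centres (C4, C5, C6) should funnel the mixture to the all‑equatorial triester anchored by the equatorial isopropyl group at C1, which sets C5 and C6.

Step 7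
Reactants: 13 all-trans triester
Product: 14 all-trans diester acid (CO2H at C6)
Conditions: H2 (1 atm), Pd/C, EtOAc, rt
Reagents that add atoms: none
Why: Hydrogenolysis cleaves only the benzyl ester, as no alkene is present at this stage.

Step 8
Reactants: 14 diester acid
Product: 15 C4-hydroxy diester acid
Conditions: KN(SiMe3)2 (2.3 equiv), THF, −78 °C; 3-phenyl-2-(phenylsulfonyl)oxaziridine, −78 °C; aq. HCl
Reagents that add atoms: 3-phenyl-2-(phenylsulfonyl)oxaziridine, O=S(=O)(N1OC1c1ccccc1)c1ccccc1
Why: Enolate hydroxylation with an N‑sulfonyloxaziridine: in the dianion the C6 carboxylate should suppress enolisation at the adjacent C5, so the ester enolate forms at C4, and the bulky oxidant should attack this exocyclic enolate from the equatorial face, anti to the C5 ester, giving equatorial OH and axial ester at C4.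

Step 9
Reactants: 15 C4-hydroxy diester acid
Product: 17 hydroxy lactone acid, via diol ester 16 (not isolated)
Conditions: NaBH4, MeOH–THF, 0 °C to rt; then 1 M HCl, rt
Reagents that add atoms: none
Why: Borohydride reduces the α‑hydroxy ester selectively (hydride delivered from the alkoxyborohydride; the C5 ester and the carboxylate stay), and acid then lactonises the axial CH2OH onto the cis C5 ester, which the trans C6 carboxyl cannot reach.

Step 10
Reactants: 17 hydroxy lactone acid
Product: 18 hydroxy lactone alcohol (CH2OH at C6)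
Conditions: BH3·THF, THF, 0 °C to rt; aqueous work-up
Reagents that add atoms: none
Why: Borane reduces the free carboxylic acid chemoselectively through the acyloxyborane, whereas the γ‑lactone reacts much more slowly.

Step 11
Reactants: 19 allyl (triphenylphosphoranylidene)acetate
Product: 21 allyl 3-[(triisopropylsilyl)oxy]-2-(triphenylphosphoranylidene)propanoate, via phosphonium chloride 20 (not isolated)
Conditions: (i-Pr)3SiOCH2Cl, PhMe, 60 °C; then aq. NaOH, CH2Cl2
Reagents that add atoms: (triisopropylsiloxy)methyl chloride, ClCO[Si](C(C)C)(C(C)C)C(C)C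
Why: C‑Alkylation of the stabilised ylide by the α‑chloro ether gives the phosphonium salt, which base converts into the α‑substituted ylide (ylide alkylation).

Step 12
Reactants: 18 hydroxy lactone alcohol; 21 silyloxymethyl ylide
Product: 23 hydroxy lactone with (E) side chain, via aldehyde 22 (not isolated)
Conditions: Dess–Martin periodinane, CH2Cl2, rt; then 21, PhMe, 80 °C
Reagents that add atoms: none
Why: Dess–Martin oxidation gives the C6 aldehyde, whose equatorial configuration is the thermodynamic one, and Wittig olefination with the α‑substituted stabilised ylide should place the ring carbon trans to the ester (E), as in the target.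

Step 13
Reactants: 23 hydroxy lactone with side chain
Product: 24 butenolide allyl ester
Conditions: methyl N-(triethylammoniosulfonyl)carbamate (Burgess dehydration), PhMe, 70 °C
Reagents that add atoms: none
Why: Burgess dehydration: syn‑elimination of the tertiary sulfamate through the cis C5–H, which is α to the lactone carbonyl, should give the conjugated tetrasubstituted butenolide.

Step 14
Reactants: 24 butenolide allyl ester
Product: 25 butenolide acid
Conditions: Pd(PPh3)4 (5 mol %), morpholine, THF, rt; acidic work-up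
Reagents that add atoms: none
Why: Deallylation catalysed by zerovalent palladium (π‑allyl formation, capture by morpholine) frees the acid under neutral conditions that spare the butenolide and the silyl ether.

Step 15
Reactants: 23 hydroxy lactone with side chain
Product: 27 diol bis(allyl ester), via lithium carboxylate 26 (not isolated)
Conditions: LiOH (1.1 equiv), THF–H2O, 0 °C; concentrate; allyl bromide, DMF, rt
Reagents that add atoms: lithium hydroxide, [Li+].[OH-]; allyl bromide, C=CCBr
Why: Saponification opens the γ‑lactone and the carboxylate is then O‑alkylated with allyl bromide; any side‑chain ester cleaved by hydroxide is re‑allylated in the same operation.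

Step 16
Reactants: 27 diol bis(allyl ester); 25 butenolide acid
Product: 29 protected dimer, via mixed anhydride 28 (not isolated)
Conditions: 2-methyl-6-nitrobenzoic anhydride, Et3N, DMAP (cat.), CH2Cl2, rt
Reagents that add atoms: none
Why: Shiina esterification: the mixed anhydride of 25 should acylate, under DMAP catalysis, the primary hydroxyl of 27 in preference to the tertiary one.

Step 17
Reactants: 29 protected dimer
Product: 30 diol bis(allyl ester) dimer
Conditions: HF·pyridine, pyridine, THF, 0 °C to rt
Reagents that add atoms: none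
Why: Fluoride cleaves both primary triisopropylsilyl ethers through Si–F bond formation and leaves the esters alone.

Step 18
Reactants: 30 diol bis(allyl ester) dimer
Product: 31 target CNP0071646.2
Conditions: Pd(PPh3)4 (5 mol %), morpholine, THF, rt; acidic work-up
Reagents that add atoms: none
Why: Allyl transfer to morpholine catalysed by zerovalent palladium removes both allyl esters; the inter‑half ester is not allylic on its oxygen side and, like the butenolide and the tertiary alcohol, should survive.

**Compound list**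

1 | dimethyl itaconate | C=C(CC(=O)OC)C(=O)OC | starting material
2 | dimethyl 2-bromo-2-(bromomethyl)butanedioate | COC(=O)CC(Br)(CBr)C(=O)OC | intermediate
3 | dimethyl 2-(bromomethyl)fumarate | COC(=O)/C=C(/C(=O)OC)CBr | intermediate
4 | (E)-4-methylpent-2-enal | CC(C)/C=C/C=O | starting material
5 | dibenzyl malonate | O=C(CC(=O)OCc1ccccc1)OCc1ccccc1 | starting material
6 | dibenzyl 2-[(3R)-4-methyl-1-oxopentan-3-yl]malonate | CC(C)[C@H](C(C(=O)OCc1ccccc1)C(=O)OCc1ccccc1)CC=O | intermediate
7 | 1-[(2E)-2,3-bis(methoxycarbonyl)prop-2-en-1-yl]-4-aza-1-azoniabicyclo[2.2.2]octane bromide | COC(=O)/C=C(/C(=O)OC)C[N+]12CCN(CC1)CC2.[Br-] | intermediate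
8 | 1,1-dibenzyl 2,3-dimethyl 1-[(3R)-4-methyl-1-oxopentan-3-yl]but-3-ene-1,1,2,3-tetracarboxylate (both C-2 epimers) | CC(C)[C@H](C(C(=O)OCc1ccccc1)(C(=O)OCc1ccccc1)C(C(=O)OC)C(=C)C(=O)OC)CC=O | intermediate
9 | (3R)-4,4-bis[(benzyloxy)carbonyl]-5,6-bis(methoxycarbonyl)-3-(propan-2-yl)hept-6-enoic acid (both C-5 epimers) | CC(C)[C@H](C(C(=O)OCc1ccccc1)(C(=O)OCc1ccccc1)C(C(=O)OC)C(=C)C(=O)OC)CC(=O)O | intermediate
10 | 1,3-dioxoisoindolin-2-yl ester of 9 | CC(C)[C@H](C(C(=O)OCc1ccccc1)(C(=O)OCc1ccccc1)C(C(=O)OC)C(=C)C(=O)OC)CC(=O)ON1C(=O)c2ccccc2C1=O | intermediate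
11 | 1,1-dibenzyl 2,3-dimethyl (6R)-6-(propan-2-yl)cyclohexane-1,1,2,3-tetracarboxylate (mixture at C-2 and C-3) | CC(C)[C@H]1CCC(C(=O)OC)C(C(=O)OC)C1(C(=O)OCc2ccccc2)C(=O)OCc3ccccc3 | intermediate
12 | 3-benzyl 1,2-dimethyl (4R)-4-(propan-2-yl)cyclohexane-1,2,3-tricarboxylate (mixture at C-1, C-2, C-3) | CC(C)[C@H]1CCC(C(=O)OC)C(C(=O)OC)C1C(=O)OCc2ccccc2 | intermediate
13 | 3-benzyl 1,2-dimethyl (1S,2R,3R,4R)-4-(propan-2-yl)cyclohexane-1,2,3-tricarboxylate (all substituents equatorial, each trans to its neighbours) | CC(C)[C@H]1CC[C@H](C(=O)OC)[C@@H](C(=O)OC)[C@@H]1C(=O)OCc2ccccc2 | intermediate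
14 | (1R,2R,3S,6R)-2,3-bis(methoxycarbonyl)-6-(propan-2-yl)cyclohexane-1-carboxylic acid (all-trans) | CC(C)[C@H]1CC[C@H](C(=O)OC)[C@@H](C(=O)OC)[C@@H]1C(=O)O | intermediate
15 | (1R,2S,3S,6R)-3-hydroxy-2,3-bis(methoxycarbonyl)-6-(propan-2-yl)cyclohexane-1-carboxylic acid (C4–OH equatorial, trans to the C5 ester) | CC(C)[C@H]1CC[C@@](O)(C(=O)OC)[C@@H](C(=O)OC)[C@@H]1C(=O)O | intermediate
16 | diol ester acid: as 15 with the C4 ester reduced to axial CH2OH | CC(C)[C@H]1CC[C@@](O)(CO)[C@@H](C(=O)OC)[C@@H]1C(=O)O | intermediate
17 | hydroxy lactone acid: cis-fused γ-lactone C4–CH2–O–CO–C5, C4–OH equatorial, CO2H at C6 and iPr at C1 equatorial | CC(C)[C@H]1CC[C@@]2(O)COC(=O)[C@H]2[C@@H]1C(=O)O | intermediate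
18 | hydroxy lactone alcohol: as 17 with CH2OH at C6 | CC(C)[C@H]1CC[C@@]2(O)COC(=O)[C@H]2[C@@H]1CO | intermediate
19 | allyl (triphenylphosphoranylidene)acetate | C=CCOC(=O)C=P(c1ccccc1)(c1ccccc1)c1ccccc1 | starting material
20 | {1-[(allyloxy)carbonyl]-2-[(triisopropylsilyl)oxy]ethyl}triphenylphosphonium chloride | C=CCOC(=O)C(CO[Si](C(C)C)(C(C)C)C(C)C)[P+](c1ccccc1)(c1ccccc1)c1ccccc1.[Cl-] | intermediate
21 | allyl 3-[(triisopropylsilyl)oxy]-2-(triphenylphosphoranylidene)propanoate | C=CCOC(=O)C(CO[Si](C(C)C)(C(C)C)C(C)C)=P(c1ccccc1)(c1ccccc1)c1ccccc1 | intermediate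
22 | hydroxy lactone aldehyde: as 17 with CHO at C6 | CC(C)[C@H]1CC[C@@]2(O)COC(=O)[C@H]2[C@@H]1C=O | intermediate
23 | hydroxy lactone with side chain: as 17 with (E)-CH=C(CH2OSi(i-Pr)3)CO2allyl at C6 | CC(C)[C@H]1CC[C@@]2(O)COC(=O)[C@H]2[C@@H]1/C=C(\CO[Si](C(C)C)(C(C)C)C(C)C)C(=O)OCC=C | intermediate
24 | butenolide allyl ester: allyl (E)-3-(5-isopropyl-3-oxo-1,3,4,5,6,7-hexahydroisobenzofuran-4-yl)-2-{[(triisopropylsilyl)oxy]methyl}acrylate, ring substituents trans | C=CCOC(=O)/C(=C/[C@H]1C2=C(CC[C@@H]1C(C)C)COC2=O)CO[Si](C(C)C)(C(C)C)C(C)C | intermediate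
25 | butenolide acid: free acid of 24 | OC(=O)/C(=C/[C@H]1C2=C(CC[C@@H]1C(C)C)COC2=O)CO[Si](C(C)C)(C(C)C)C(C)C | intermediate
26 | lithium carboxylate: ring-opened 23 (C5–CO2Li, C4–OH, C4–CH2OH) | CC(C)[C@H]1CC[C@@](O)(CO)[C@@H](C(=O)[O-])[C@@H]1/C=C(\CO[Si](C(C)C)(C(C)C)C(C)C)C(=O)OCC=C.[Li+] | intermediate
27 | diol bis(allyl ester): C5–CO2allyl, C4(OH)CH2OH, side chain as in 23 | CC(C)[C@H]1CC[C@@](O)(CO)[C@@H](C(=O)OCC=C)[C@@H]1/C=C(\CO[Si](C(C)C)(C(C)C)C(C)C)C(=O)OCC=C | intermediate
28 | mixed anhydride of 25 with 2-methyl-6-nitrobenzoic acid | Cc1cccc([N+](=O)[O-])c1C(=O)OC(=O)/C(=C/[C@H]1C2=C(CC[C@@H]1C(C)C)COC2=O)CO[Si](C(C)C)(C(C)C)C(C)C | intermediate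
29 | protected dimer: 27 acylated at the primary hydroxyl by 25 | CC(C)[C@H]1CC[C@@](O)(COC(=O)/C(=C/[C@H]2C3=C(CC[C@@H]2C(C)C)COC3=O)CO[Si](C(C)C)(C(C)C)C(C)C)[C@@H](C(=O)OCC=C)[C@@H]1/C=C(\CO[Si](C(C)C)(C(C)C)C(C)C)C(=O)OCC=C | intermediate
30 | bis(allyl ester) of the target | CC(C)[C@H]1CC[C@@](O)(COC(=O)/C(=C/[C@H]2C3=C(CC[C@@H]2C(C)C)COC3=O)CO)[C@@H](C(=O)OCC=C)[C@@H]1/C=C(\CO)C(=O)OCC=C | intermediate
31 | CNP0071646.2 | CC(C)[C@H]1CC[C@@](O)(COC(=O)/C(=C/[C@H]2C3=C(CC[C@@H]2C(C)C)COC3=O)CO)[C@@H](C(=O)O)[C@@H]1/C=C(\CO)C(=O)O | target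

**Count and risks**

Total step count: 18. Longest linear sequence: 15 steps (2–10, 12, 13, 14, 16, 17, 18).

Step 3. The fully substituted malonate carbanion of 6 must add to a carbon that itself carries an ester. Steric retardation could let proton transfer, aldol self‑condensation of the aldehyde, or attack at the CH2–N carbon take over. The fallback sets out from 6 and comes back at 12; it shrinks the nucleophile by decarboxylating before, not after, the C5–C6 bond is made. Pinnick oxidation of 6 would give (3R)-4,4-bis[(benzyloxy)carbonyl]-3-(propan-2-yl)butanoic acid F1. Krapcho dealkoxycarbonylation (LiCl, wet DMSO, heat) would give the hemiester 5-(benzyloxy)-5-oxo-3-(propan-2-yl)pentanoic acid F2. Its dianion (LiN(i-Pr)2, 2.2 equiv, THF, −78 °C), a secondary ester enolate, would be added to 3 by addition–elimination to give the itaconate acid 4-[(benzyloxy)carbonyl]-5,6-bis(methoxycarbonyl)-3-(propan-2-yl)hept-6-enoic acid F3. Its N‑hydroxyphthalimide ester F4, cyclised under the conditions of step 5, would give 12 directly.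

Step 8. Enolisation could compete at C5, the oxidant could attack from the axial face, or the enolate could add to the sulfonimine by‑product. The fallback sets out from 14 and comes back at 18; it uses ring strain instead of charge to block C5. BH3·THF would reduce the acid of 14, and the new CH2OH would close onto the neighbouring C5 ester to give the trans‑fused lactone ester F5. Enolisation of its ring‑fusion α‑carbon is disfavoured, so KN(SiMe3)2 and the oxaziridine should hydroxylate C4 only, giving the hydroxy ester F6. NaBH4 would reduce the α‑hydroxy ester to the diol lactone F7, and acid‑catalysed translactonisation to the more stable cis‑fused lactone would give 18.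

Step 16 (with step 15). The γ‑hydroxy allyl ester 27 could relactonise to 23, with loss of allyl alcohol, faster than its hindered primary hydroxyl is acylated. The fallback sets out from 25 and 26 and comes back at 29; it acylates while C5 is still a carboxylate, which cannot lactonise. 25 would be converted with 1,1′‑carbonyldiimidazole into the acyl imidazolide F8. Dried 26 would be deprotonated at the primary hydroxyl (LiN(SiMe3)2, 1 equiv, THF, −78 °C) and acylated by F8; acidification would give the coupled C5 acid F9. Allylation of its caesium salt (allyl bromide, Cs2CO3, DMF) would give 29.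

**Further compounds**

F1 | step 3 | (3R)-4,4-bis[(benzyloxy)carbonyl]-3-(propan-2-yl)butanoic acid | CC(C)[C@H](C(C(=O)OCc1ccccc1)C(=O)OCc1ccccc1)CC(=O)O
F2 | step 3 | 5-(benzyloxy)-5-oxo-3-(propan-2-yl)pentanoic acid (isopropyl carbon arranged as in 6) | CC(C)[C@H](CC(=O)OCc1ccccc1)CC(=O)O
F3 | step 3 | 4-[(benzyloxy)carbonyl]-5,6-bis(methoxycarbonyl)-3-(propan-2-yl)hept-6-enoic acid (mixture at C-4 and C-5) | CC(C)[C@H](C(C(=O)OCc1ccccc1)C(C(=O)OC)C(=C)C(=O)OC)CC(=O)O
F4 | step 3 | 1,3-dioxoisoindolin-2-yl ester of F3 | CC(C)[C@H](C(C(=O)OCc1ccccc1)C(C(=O)OC)C(=C)C(=O)OC)CC(=O)ON1C(=O)c2ccccc2C1=O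
F5 | step 8 | trans-fused lactone ester (C6–CH2–O–CO–C5 lactone, equatorial CO2Me at C4) | CC(C)[C@H]1CC[C@H](C(=O)OC)[C@H]2C(=O)OC[C@H]12
F6 | step 8 | C4-hydroxy derivative of F5 (OH equatorial, CO2Me axial) | CC(C)[C@H]1CC[C@@](O)(C(=O)OC)[C@H]2C(=O)OC[C@H]12
F7 | step 8 | diol lactone (F6 with the ester reduced to CH2OH) | CC(C)[C@H]1CC[C@@](O)(CO)[C@H]2C(=O)OC[C@H]12
F8 | step 16 | acyl imidazolide of 25 | O=C(n1ccnc1)/C(=C/[C@H]1C2=C(CC[C@@H]1C(C)C)COC2=O)CO[Si](C(C)C)(C(C)C)C(C)C
F9 | step 16 | coupled dimer with free C5 carboxylic acid (29 lacking the C5 allyl group) | CC(C)[C@H]1CC[C@@](O)(COC(=O)/C(=C/[C@H]2C3=C(CC[C@@H]2C(C)C)COC3=O)CO[Si](C(C)C)(C(C)C)C(C)C)[C@@H](C(=O)O)[C@@H]1/C=C(\CO[Si](C(C)C)(C(C)C)C(C)C)C(=O)OCC=C
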